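(The numbers in the tables were computed on assumed constants, noise included.)

We charge 1.0 mM of substrate and 5.00 mM of partner, and ask what side product stands at 15 min when one or the other is fed slowly.

| setting | delta | gamma | theta | eta | oak | larch | maple |
|---|---|---|---|---|---|---|---|
| substrate | 1 mM | 1 mM | 1 mM | 1.5 mM | 1.0 mM (fed, over 10 min) | 1.0 mM | 1.0 mM |
| partner | 5 mM | 2.5 mM | 3.8 mM | 5 mM | 5.00 mM | 5.00 mM (fed, over 10 min) | 5.00 mM |
| remark | run made earlier | run made earlier | run made earlier | run made earlier | all else is in the flask from the start; the feed brings no volume worth counting | all else is in the flask from the start; the feed brings no volume worth counting | everything together at the start |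
| time |  |  |  |  | 15 min | 15 min | 15 min |

| run | time / min | side product / % | target / % |
|---|---|---|---|
| delta | 1.50 | 36.0 | 27.1 |
| delta | 3.00 | 53.7 | 13.7 |
| delta | 5.00 | 60.1 | 8.1 |
| delta | 6.00 | 62.1 | 8.2 |
| delta | 8.00 | 63.3 | 4.0 |
| delta | 10.0 | 65.2 | 4.3 |
| gamma | 1.50 | 16.5 | 22.2 |
| gamma | 3.00 | 28.7 | 13.5 |
| gamma | 5.00 | 35.3 | 7.7 |
| gamma | 6.00 | 37.6 | 6.5 |
| gamma | 8.00 | 38.3 | 5.0 |
| gamma | 10.0 | 39.2 | 3.1 |
| theta | 1.50 | 26.4 | 23.8 |
| theta | 3.00 | 41.9 | 14.4 |
| theta | 5.00 | 50.4 | 9.2 |
| theta | 6.00 | 50.1 | 8.0 |
| theta | 8.00 | 54.3 | 7.6 |
| theta | 10.0 | 54.4 | 4.5 |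
| eta | 0.667 | 14.0 | 27.3 |
| eta | 1.33 | 36.5 | 22.1 |
| eta | 2.50 | 50.7 | 11.6 |
| eta | 5.00 | 59.0 | 6.3 |
| eta | 10.0 | 63.2 | 2.6 |

(scatter of a reading: 1 percentage point)



- the flask with the highest amount of side product, in percent of the substrate charged ("all alike" if they lie within 1.5 percentage points) (oak / larch / maple / all alike)
- final side product, as a percentage of the substrate charged, in oak
- final side product, as a percentage of the substrate charged, in larch
- final side product, as a percentage of the substrate charged, in maple

In the delta run, the readings of target plus side product level off, the last at 69.5 % of the substrate, although partner was in excess, so we suppose that partner also decays by itself, with lifetime τ. Integrating the division of partner between substrate and decay gives: partner charged = substrate converted + K ln(substrate charged / substrate left). Here K, the partner lost to decay while substrate falls by a factor e, is 3.63 mM from delta, and gamma gives 3.78 mM. The rise to that level in delta reads as τ = 0.820 min.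

With the substrate all in the flask from the start, the balance counts partner however it enters, so we expect larch and maple to convert what delta converted. Oak differs: since τ is shorter than the feed time, 10 min, we reckon the converted share as σ = τ·partner/(K·feed time), or 11.3 %.

The reciprocal of target grows in delta at κ = 2.47 mM⁻¹ min⁻¹. Subtracting the target that remains, we reckon side product at 9.12 % in oak, 61.4 % in larch, counting its target's age from the feed's end, and 66.9 % in maple.

The forecast gave 64 % for oak, 25 % for larch and 65.5 % for maple, holding that “Larch starves the substrate of partner early”. The flasks give 8.13 %, 64.1 % and 67.0 %, so the highest is maple.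

    partner → decomposed reagent (k = 0.0154 s⁻¹)
    target + by-product → side product (k = 49.0 M⁻¹ s⁻¹)
    substrate + partner → target + by-product (k = 4.24 M⁻¹ s⁻¹)

In oak at 0.730 min, partner has a half-life of 0.75 min by decay into decomposed reagent but 49 min by reaction with substrate, a rate ratio of 66. That ratio is K over the substrate present, so with K = 3.63 mM, as read from delta, we reckon that oak then held 0.0550 mM of substrate, out of 0.0730 mM fed. For the neighbouring flask, oak with 1.2 mM of partner, σ is 2.71 %, and that flask ends with 96.9 % of its substrate unconverted.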